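**Plan**

1. Locants: C1 (benzoyl bridgehead)–C2(=O)–C3–C4(=O)–C5 (geranyl bridgehead)–C6H2–C7H–C8Me2–C1, with C9(=O) between C1 and C5, C7–C10H2–C11H–C3, and the cyclopentane C3–C11–C12Me2–C13H2–C14H2. Enabling feature: C6–C7=C8Me2 is a prenyl group on C5, C10 can be an aldehyde on a cyclopentane spiro-fused at C3, and C8 lies next to the enol carbon C1 of the ring C1–C2–C3–C4–C5–C9.
2. Retrosynthesis: cut C10–O (deoxygenation), then C7–C10 and C1–C8 together (cation cascade) to a spiro acyl-trione aldehyde. Then cut C5–geranyl, then C4–C5 and C1–C2 (trione ring) to a bicyclic lactone acid chloride and prenylated benzoylacetone. Then cut C3–C14 and C3–C11 to a bromo aldehyde and bromomalonate.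
3. Forward ring order: γ-lactone, then cyclopentane (cis-fused bicyclic lactone), then the trione ring by acylation and Claisen closure (spiro at C3), then geranylation at C5. The seven-membered ring C3–C4–C5–C6–C7–C10–C11 and the six-membered ring C5–C6–C7–C8–C1–C9 form together last.
4. Stereochemistry: C11 comes from an organocatalytic photoredox α-alkylation of an aldehyde. C3 comes from the cis ring fusion of the lactone (its carbonyl becomes C2, the free carboxyl C4). C5 comes from geranylation anti to the silyloxymethyl arm on C11. C7 and C1 follow from the cage, and the C10 carbinol is removed.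

Key step: step 14

Assumption: the radical alkylation in step 3 follows the usual enamine model (attack anti to the C5 methyl group of the (2R,5S)-imidazolidinone), which for this aldehyde corresponds to the 2S product; the antipodal catalyst would be used if the sense proved opposite.

**Route**

Step 1
Reactants: 1 methyl 3,3-dimethylpent-4-enoate
Product: 2 methyl 5-bromo-3,3-dimethylpentanoate
Conditions: HBr (g), (PhCO2)2 (cat.), hexane, 0 °C
Reagents that add atoms: hydrogen bromide, Br
Why: Peroxide-initiated radical-chain hydrobromination adds bromine to the terminal carbon of the monosubstituted alkene (anti-Markovnikov), and the ester is inert.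

Step 2
Reactants: 2 methyl 5-bromo-3,3-dimethylpentanoate
Product: 3 5-bromo-3,3-dimethylpentanal
Conditions: i-Bu2AlH (1.05 equiv), CH2Cl2, −78 °C; MeOH, then aq. work-up
Reagents that add atoms: none
Why: Partial reduction of a methyl ester with i-Bu2AlH stops at the aluminium hemiacetal at −78 °C and gives the aldehyde on hydrolysis, with the primary bromide untouched.

Step 3
Reactants: 3 5-bromo-3,3-dimethylpentanal (1.5 equiv); 4 diethyl bromomalonate
Product: 5 diethyl 2-[(2S)-5-bromo-3,3-dimethyl-1-oxopentan-2-yl]propanedioate
Conditions: Ru(bpy)3Cl2 (0.5 mol %), (2R,5S)-2-tert-butyl-3,5-dimethylimidazolidin-4-one·TfOH (20 mol %), 2,6-lutidine, DMF, visible light, 20 °C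
Reagents that add atoms: none
Why: Enantioselective organocatalytic photoredox α-alkylation of an aldehyde, in which the malonyl radical released from 4 adds to the E-enamine on the face away from the catalyst's C5 methyl group and so sets C11; the unactivated primary bromide is not reduced.

Step 4
Reactants: 5 diethyl 2-[(2S)-5-bromo-3,3-dimethyl-1-oxopentan-2-yl]propanedioate
Product: 7 ethyl (4S)-4-(4-bromo-2-methylbutan-2-yl)-2-oxooxolane-3-carboxylate, via hydroxy diester 6 (not isolated)
Conditions: NaBH4, EtOH, −20 °C; 1 M HCl; then TsOH·H2O (cat.), toluene, 50 °C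
Reagents that add atoms: none
Why: Chemoselective NaBH4 reduction removes the epimerisable α-formyl centre at once, and the γ-hydroxy malonate closes to the γ-lactone by acid-catalysed transesterification without touching C11.

Step 5
Reactants: 7 ethyl (4S)-4-(4-bromo-2-methylbutan-2-yl)-2-oxooxolane-3-carboxylate
Product: 8 ethyl (3aS,6aR)-6,6-dimethyl-3-oxohexahydro-1H-cyclopenta[c]furan-3a-carboxylate
Conditions: K2CO3, DMF, 20 → 40 °C
Reagents that add atoms: none
Why: Intramolecular C-alkylation of the malonate-type lactone enolate (five-membered exo closure, helped by the gem-dimethyl group) forms the cyclopentane, and because only the cis-fused bicycle can form, the lactone carbonyl (future C2) is cis and the ester (future C4) trans to C10, which fixes C3 relative to C11.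

Step 6
Reactants: 8 ethyl (3aS,6aR)-6,6-dimethyl-3-oxohexahydro-1H-cyclopenta[c]furan-3a-carboxylate
Product: 10 (3aS,6aR)-6,6-dimethyl-3-oxohexahydro-1H-cyclopenta[c]furan-3a-carboxylic acid, via hydroxy diacid 9 (not isolated)
Conditions: KOH, EtOH–H2O, 80 °C; then 2 M HCl to pH 1, 20 °C
Reagents that add atoms: potassium hydroxide, [K+].[OH-]
Why: Saponification of both acyl groups followed by acidification, on which only the carboxyl cis to the hydroxymethyl group can re-lactonise, so the two carbonyl groups on C3 stay distinguished (kept at room temperature to avoid decarboxylation).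

Step 7
Reactants: 10 (3aS,6aR)-6,6-dimethyl-3-oxohexahydro-1H-cyclopenta[c]furan-3a-carboxylic acid
Product: 11 (3aR,6aR)-6,6-dimethyl-3-oxohexahydro-1H-cyclopenta[c]furan-3a-carbonyl chloride
Conditions: (COCl)2, DMF (cat.), CH2Cl2, 0 → 20 °C; used crude
Reagents that add atoms: oxalyl chloride, ClC(=O)C(Cl)=O
Why: Standard acid chloride formation through the chloroiminium species; the quaternary α-carbon excludes ketene formation and the lactone is inert.

Step 8
Reactants: 12 benzoylacetone; 13 prenyl bromide
Product: 14 7-methyl-1-phenyloct-6-ene-1,3-dione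
Conditions: LiN(i-Pr)2 (2.1 equiv), THF, 0 °C; 13, −78 → 0 °C; 1 M HCl
Reagents that add atoms: none
Why: γ-Alkylation of a 1,3-diketone dianion, whose terminal carbanion is the more nucleophilic site and displaces the allylic bromide by SN2.

Step 9
Reactants: 11 (3aR,6aR)-6,6-dimethyl-3-oxohexahydro-1H-cyclopenta[c]furan-3a-carbonyl chloride; 14 7-methyl-1-phenyloct-6-ene-1,3-dione (2.2 equiv)
Product: 16 (1R,5S)-7-benzoyl-6,10-dihydroxy-1-(hydroxymethyl)-2,2-dimethyl-9-(3-methylbut-2-en-1-yl)spiro[4.5]deca-6,9-dien-8-one, via triketone lactone 15 (not isolated)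
Conditions: 14, LiN(i-Pr)2 (4.4 equiv), THF, 0 °C; 11, −78 → −20 °C; then 20 → 45 °C; cold 1 M HCl
Reagents that add atoms: none
Why: C-acylation of the diketone dianion at its γ-carbon (C5) by the acid chloride, which is far more electrophilic than the lactone, is followed by an intramolecular Claisen (Dieckmann-type) acylation of the central carbon C1 by the lactone carbonyl, which frees the C10 alkoxide; C3 keeps the configuration fixed in 8 because the trans acyl group has become C4 and the cis lactone carbonyl C2, and any enol lactone from O-acylation is reopened by the alkoxide so that the stable trione enolate accumulates.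

Step 10
Reactants: 16 (1R,5S)-7-benzoyl-6,10-dihydroxy-1-(hydroxymethyl)-2,2-dimethyl-9-(3-methylbut-2-en-1-yl)spiro[4.5]deca-6,9-dien-8-one
Product: 17 (1R,5S)-7-benzoyl-1-{[tert-butyl(diphenyl)silyl]oxymethyl}-6,10-dihydroxy-2,2-dimethyl-9-(3-methylbut-2-en-1-yl)spiro[4.5]deca-6,9-dien-8-one
Conditions: TBDPSCl, imidazole, DMF, 20 °C; then K2CO3, MeOH, 0 °C; work-up at pH 4
Reagents that add atoms: tert-butyl(chloro)diphenylsilane, CC(C)(C)[Si](Cl)(c1ccccc1)c1ccccc1
Why: Silylation of the primary alcohol, with any enol silyl ether cleaved by the methanolic K2CO3 wash; the bulky silyl ether protects the C10 oxygen and screens the lower face of the trione ring.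

Step 11
Reactants: 17 (silyl ether of 16); 18 geranyl bromide
Product: 19 (1R,5R,9S)-7-benzoyl-1-{[tert-butyl(diphenyl)silyl]oxymethyl}-9-[(2E)-3,7-dimethylocta-2,6-dien-1-yl]-6-hydroxy-2,2-dimethyl-9-(3-methylbut-2-en-1-yl)spiro[4.5]dec-6-ene-8,10-dione
Conditions: NaOMe (2.2 equiv), MeOH–THF, −10 °C; 18 (1.2 equiv), −10 → 0 °C; 1 M HCl
Reagents that add atoms: none
Why: C-alkylation of the acyl-trione dianion at C5, the only nucleophilic ring carbon left (lupulone-type dearomative allylation in a protic medium that disfavours O-alkylation); the electrophile should enter from the upper face, anti to C11 and its silyloxymethyl arm, which places geranyl cis to C14 and prenyl cis to C11.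

Step 12
Reactants: 19 (geranylated silyl ether)
Product: 20 (1R,5R,9S)-7-benzoyl-9-[(2E)-3,7-dimethylocta-2,6-dien-1-yl]-6-hydroxy-1-(hydroxymethyl)-2,2-dimethyl-9-(3-methylbut-2-en-1-yl)spiro[4.5]dec-6-ene-8,10-dione
Conditions: HF·pyridine, pyridine, THF, 0 → 20 °C
Reagents that add atoms: none
Why: Fluoride-mediated cleavage of the silyl ether under buffered, non-basic conditions that leave the enol, the alkenes and the quaternary centres alone.

Step 13
Reactants: 20 (C10 alcohol)
Product: 21 (1R,5R,9S)-7-benzoyl-9-[(2E)-3,7-dimethylocta-2,6-dien-1-yl]-6-hydroxy-2,2-dimethyl-9-(3-methylbut-2-en-1-yl)-8,10-dioxospiro[4.5]dec-6-ene-1-carbaldehyde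
Conditions: Dess–Martin periodinane (1.3 equiv), CH2Cl2, 0 °C; used at once
Reagents that add atoms: none
Why: Dess–Martin oxidation of the primary alcohol under neutral conditions at low temperature gives the aldehyde without epimerisation at C11 (flanked by two quaternary carbons) or over-oxidation.

Step 14
Reactants: 21 (spiro acyl-trione aldehyde)
Product: 22 C10-hydroxy cage compound (target skeleton with OH on C10, one C10 epimer drawn)
Conditions: Me2AlCl (3.0 equiv), CH2Cl2, −78 → −20 °C; 1 M HCl, 0 °C
Reagents that add atoms: none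
Why: Proposed new method: Me2AlCl converts the acyl-trione enol into a chelated chloro(methyl)aluminium enolate (methane is lost) and a further equivalent activates the C10 aldehyde, the C7=C8 alkene of the lower-face prenyl group attacks C10 through its less substituted carbon C7 (Prins addition), and the tertiary C8 cation is captured by the enolate carbon C1. The closest known reactions are the Me2AlCl-promoted intramolecular Prins and carbonyl–ene cyclisations of prenyl-type alkenes and the acid-mediated closure of tertiary cations onto the enol carbon of prenylated acylphloroglucinol-derived triones to give bicyclo[3.3.1]nonane-triones, each known alone but not run as one cascade on this substrate class. Ring C3–C4–C5–C6–C7–C10–C11 closes in a seven-membered mode that is exo for both the carbonyl and the alkene, and ring C5–C6–C7–C8–C1–C9 closes by a six-membered C-alkylation of the enol (enol double bond outside the new ring) at the trigonal cation. C7 is fixed because C6 on C5 and C10 on C11 both lie on the lower face of the trione ring, so the bond can form only with the C7 hydrogen pointing outward; C1 is fixed because C8 can reach it only from that same face; C10 follows the aldehyde rotamer and either epimer serves. The step needs the prenyl and not the geranyl alkene to react, which the C5 configuration secures because the upper-face geranyl group cannot reach C10. It also needs C- over O-capture of the cation, which the aluminium chelate on the enol oxygens and the reversibility of tertiary ether formation favour, while an aldol between C1 and C10 is a reversible detour.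

Step 15
Reactants: 22 C10-hydroxy cage compound
Product: 23 C10 O-phenyl thionocarbonate of 22
Conditions: PhOC(S)Cl, pyridine, DMAP (cat.), CH2Cl2, 20 → 40 °C
Reagents that add atoms: O-phenyl chlorothionoformate, S=C(Cl)Oc1ccccc1
Why: Thioacylation of the secondary alcohol under nucleophilic catalysis (first half of the Barton–McCombie deoxygenation), with neutral conditions that avoid alkoxide-triggered retro-Claisen cleavage of the non-enolisable triketone.

Step 16
Reactants: 23 C10 O-phenyl thionocarbonate
Product: 24 target CNP0168637.1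
Conditions: Bu3SnH, AIBN, toluene, 100 °C
Reagents that add atoms: none
Why: Barton–McCombie radical deoxygenation, in which the stannyl radical adds to the thiocarbonyl group, the C10–O bond fragments to a secondary radical and hydrogen transfer from Bu3SnH gives the methylene group; no stereocentre is touched and the trisubstituted alkenes are too remote to trap the radical.

**Compound list**

1 | methyl 3,3-dimethylpent-4-enoate | COC(=O)CC(C)(C)C=C | starting material
2 | methyl 5-bromo-3,3-dimethylpentanoate | COC(=O)CC(C)(C)CCBr | intermediate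
3 | 5-bromo-3,3-dimethylpentanal | O=CCC(C)(C)CCBr | intermediate
4 | diethyl bromomalonate | CCOC(=O)C(Br)C(=O)OCC | starting material
5 | diethyl 2-[(2S)-5-bromo-3,3-dimethyl-1-oxopentan-2-yl]propanedioate | CCOC(=O)C(C(=O)OCC)[C@H](C=O)C(C)(C)CCBr | intermediate
6 | diethyl 2-[(2S)-5-bromo-1-hydroxy-3,3-dimethylpentan-2-yl]propanedioate (hydroxy diester, not isolated) | CCOC(=O)C(C(=O)OCC)[C@H](CO)C(C)(C)CCBr | intermediate
7 | ethyl (4S)-4-(4-bromo-2-methylbutan-2-yl)-2-oxooxolane-3-carboxylate (C3 epimerisable, unspecified) | CCOC(=O)C1C(=O)OC[C@@H]1C(C)(C)CCBr | intermediate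
8 | ethyl (3aS,6aR)-6,6-dimethyl-3-oxohexahydro-1H-cyclopenta[c]furan-3a-carboxylate (cis-fused) | CCOC(=O)[C@]12CCC(C)(C)[C@H]1COC2=O | intermediate
9 | (2R)-2-(hydroxymethyl)-3,3-dimethylcyclopentane-1,1-dicarboxylic acid (hydroxy diacid, not isolated) | OC(=O)C1(C(O)=O)CCC(C)(C)[C@H]1CO | intermediate
10 | (3aS,6aR)-6,6-dimethyl-3-oxohexahydro-1H-cyclopenta[c]furan-3a-carboxylic acid | OC(=O)[C@]12CCC(C)(C)[C@H]1COC2=O | intermediate
11 | (3aR,6aR)-6,6-dimethyl-3-oxohexahydro-1H-cyclopenta[c]furan-3a-carbonyl chloride | ClC(=O)[C@]12CCC(C)(C)[C@H]1COC2=O | intermediate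
12 | benzoylacetone (1-phenylbutane-1,3-dione) | CC(=O)CC(=O)c1ccccc1 | starting material
13 | prenyl bromide (1-bromo-3-methylbut-2-ene) | CC(C)=CCBr | starting material
14 | 7-methyl-1-phenyloct-6-ene-1,3-dione | CC(C)=CCCC(=O)CC(=O)c1ccccc1 | intermediate
15 | 1-[(3aS,6aR)-6,6-dimethyl-3-oxohexahydro-1H-cyclopenta[c]furan-3a-yl]-2-(3-methylbut-2-en-1-yl)-5-phenylpentane-1,3,5-trione (triketone lactone, not isolated; chain C2 enolisable, unspecified) | CC(C)=CCC(C(=O)CC(=O)c1ccccc1)C(=O)[C@]12CCC(C)(C)[C@H]1COC2=O | intermediate
16 | (1R,5S)-7-benzoyl-6,10-dihydroxy-1-(hydroxymethyl)-2,2-dimethyl-9-(3-methylbut-2-en-1-yl)spiro[4.5]deca-6,9-dien-8-one (one enol tautomer; C2 carbonyl carbon cis to C10 on the cyclopentane) | CC(C)=CCC1=C(O)[C@@]2(CCC(C)(C)[C@H]2CO)C(O)=C(C(=O)c2ccccc2)C1=O | intermediate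
17 | (1R,5S)-7-benzoyl-1-{[tert-butyl(diphenyl)silyl]oxymethyl}-6,10-dihydroxy-2,2-dimethyl-9-(3-methylbut-2-en-1-yl)spiro[4.5]deca-6,9-dien-8-one | CC(C)=CCC1=C(O)[C@@]2(CCC(C)(C)[C@H]2CO[Si](c2ccccc2)(c2ccccc2)C(C)(C)C)C(O)=C(C(=O)c2ccccc2)C1=O | intermediate
18 | geranyl bromide ((2E)-1-bromo-3,7-dimethylocta-2,6-diene) | CC(C)=CCC/C(C)=C/CBr | starting material
19 | (1R,5R,9S)-7-benzoyl-1-{[tert-butyl(diphenyl)silyl]oxymethyl}-9-[(2E)-3,7-dimethylocta-2,6-dien-1-yl]-6-hydroxy-2,2-dimethyl-9-(3-methylbut-2-en-1-yl)spiro[4.5]dec-6-ene-8,10-dione (prenyl cis to C11, geranyl cis to C14) | CC(C)=CCC/C(C)=C/C[C@@]1(CC=C(C)C)C(=O)[C@@]2(CCC(C)(C)[C@H]2CO[Si](c2ccccc2)(c2ccccc2)C(C)(C)C)C(O)=C(C(=O)c2ccccc2)C1=O | intermediate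
20 | (1R,5R,9S)-7-benzoyl-9-[(2E)-3,7-dimethylocta-2,6-dien-1-yl]-6-hydroxy-1-(hydroxymethyl)-2,2-dimethyl-9-(3-methylbut-2-en-1-yl)spiro[4.5]dec-6-ene-8,10-dione | CC(C)=CCC/C(C)=C/C[C@@]1(CC=C(C)C)C(=O)[C@@]2(CCC(C)(C)[C@H]2CO)C(O)=C(C(=O)c2ccccc2)C1=O | intermediate
21 | (1R,5R,9S)-7-benzoyl-9-[(2E)-3,7-dimethylocta-2,6-dien-1-yl]-6-hydroxy-2,2-dimethyl-9-(3-methylbut-2-en-1-yl)-8,10-dioxospiro[4.5]dec-6-ene-1-carbaldehyde (precursor of the key step) | CC(C)=CCC/C(C)=C/C[C@@]1(CC=C(C)C)C(=O)[C@@]2(CCC(C)(C)[C@H]2C=O)C(O)=C(C(=O)c2ccccc2)C1=O | intermediate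
22 | C10-hydroxy cage compound: bicyclo[3.3.1]nonane-2,4,9-trione with C1 benzoyl, C5 geranyl, C8 gem-dimethyl, the C7–C10(OH)–C11 bridge to C3 and the fused 12,12-dimethylcyclopentane; configuration of the target, one C10 epimer drawn | CC(C)=CCC/C(C)=C/C[C@@]12C[C@H]3[C@@H](O)[C@@H]4C(C)(C)CC[C@]4(C1=O)C(=O)[C@@](C(=O)c1ccccc1)(C2=O)C3(C)C | intermediate
23 | C10 O-phenyl thionocarbonate of 22 | CC(C)=CCC/C(C)=C/C[C@@]12C[C@H]3[C@@H](OC(=S)Oc5ccccc5)[C@@H]4C(C)(C)CC[C@]4(C1=O)C(=O)[C@@](C(=O)c1ccccc1)(C2=O)C3(C)C | intermediate
24 | CNP0168637.1 | CC(C)=CCC/C(C)=C/C[C@@]12C[C@H]3C[C@@H]4C(C)(C)CC[C@]4(C1=O)C(=O)[C@@](C(=O)c1ccccc1)(C2=O)C3(C)C | target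

**Step count and risks**

Total steps: 16. Longest linear sequence: 15 (steps 1–7 and 9–16; step 8 is a one-step side branch).

Steps most likely to fail:

1. Step 14 (proposed new method). The C8 cation may lose a proton (ene-type termination), take chloride or methyl from aluminium, or be captured by an enol oxygen before C1 closes. Fallback, from 21, with the two bond formations separated into known reactions: heating 21 in toluene, or brief exposure to one equivalent of Me2AlCl at −78 °C, should give by intramolecular carbonyl–ene cyclisation the isopropenyl homoallylic alcohol F1 (C7–C10 formed, isopropenyl on C7). Treatment of this alcohol with TsOH·H2O in CH2Cl2 (or formic acid) protonates the isopropenyl group in the Markovnikov sense. The C8 cation, now generated under equilibrating conditions in which O-cyclised ethers reopen, closes onto C1 and the route is rejoined at 22.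

2. Step 9. The dianion may be acylated on oxygen or twice, and the ring may close through the C9 enol oxygen to a pyranone instead of through C1. Fallback, from 14 and 11: 14 is converted (Et3N/Me3SiCl, then LiN(i-Pr)2/Me3SiCl) into the 1,3-bis(trimethylsilyloxy)diene F2. This neutral dienol ether is acylated at its terminal carbon by 11 (Me3SiOTf cat., CH2Cl2, −78 → 20 °C), a known route to 1,3,5-tricarbonyl compounds. Aqueous work-up gives 15, now isolated, and ring closure with DBU in toluene at 80 °C rejoins the route at 16.

3. Step 11. Facial discrimination at C5 may be weak (the two faces differ mainly through the remote silyloxymethyl arm) and O-alkylation may compete. Fallback, from 17: the SN2 alkylation is replaced by a palladium-catalysed allylic alkylation (Tsuji–Trost) with geranyl methyl carbonate F3, made from geraniol and methyl chloroformate. Conditions would be Pd2(dba)3 (a zerovalent palladium source) with a chiral N,N'-(cyclohexane-1,2-diyl)bis(2-diphenylphosphinobenzamide) ligand in THF at 0 °C. The soft enolate attacks the unsubstituted allyl terminus at carbon, and the ligand enantiomer matched to upper-face attack is chosen; the route is rejoined at 19.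

**Further compounds**

F1 | step 14 | carbonyl–ene product of 21: C7–C10 bonded, isopropenyl on C7, C10 hydroxyl, C1/C2 enol intact | CC(C)=CCC/C(C)=C/C[C@@]12C[C@H](C(C)=C)[C@@H](O)[C@@H]3C(C)(C)CC[C@]3(C1=O)C(O)=C(C(=O)c1ccccc1)C2=O
F2 | step 9 | 1,3-bis(trimethylsilyloxy)diene of 14 (7-methyl-1-phenyl-1,3-bis(trimethylsilyloxy)octa-1,3,6-triene, enol geometry unspecified) | CC(C)=CCC=C(O[Si](C)(C)C)C=C(O[Si](C)(C)C)c1ccccc1
F3 | step 11 | geranyl methyl carbonate | CC(C)=CCC/C(C)=C/COC(=O)OC
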